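## Retrosynthetic overview

1. The target comes from a bicyclic silyl ether / 2-(trimethylsilyl)ethyl ester by desilylation and oxidation; the ring ethyl group (C7) is installed by Negishi coupling of an enol triflate.
2. The enol triflate comes from an acyclic dienone–enoate by a one-pot intramolecular double Michael addition. The cyclopentane closes first (5-exo, C3a–C7a bond), then the cyclohexene (6-endo, C4–C5 bond, both quaternary centres), and the final enolate is trapped as the triflate.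
3. The dienone–enoate comes from an aldehyde and a dienyl iodide by Nozaki–Hiyama–Kishi coupling and oxidation.
4. The aldehyde comes from (R)-2-ethylpent-4-enal (Evans allylation, sets C1) and a chiral silyl dienolate (vinylogous Mukaiyama aldol, sets C3 and a temporary C2 carbinol). The dienyl iodide comes from a styryl enyne by syn-ethylcupration and iodination.

Assumption: locants C1–C7a are those of the 1H-indene skeleton of the target (C1 ethyl, C2 ketone, C3 methyl, C4 acid, C5 styryl, C7 ethyl), and the silyl dienolate is taken to react on the face opposite its isopropyl group, which is why the D-valinol auxiliary is used.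

## Route

Step 1
Reactants: 1 (S)-4-benzyloxazolidin-2-one; 2 butanoyl chloride
Product: 4 (S)-4-benzyl-3-butanoyloxazolidin-2-one, via N-lithio oxazolidinone 3 (not isolated)
Conditions: n-BuLi, THF, −78 °C; then 2, −78 → 0 °C
Reagents that add atoms: none
Why: N-acylation of the lithiated carbamate by the acid chloride attaches the Evans auxiliary to the four-carbon unit that becomes C1, its ethyl group and C2.

Step 2
Reactants: 4 (S)-4-benzyl-3-butanoyloxazolidin-2-one; 5 allyl iodide
Product: 7 (S)-4-benzyl-3-[(R)-2-ethylpent-4-enoyl]oxazolidin-2-one, via sodium Z-enolate 6 (not isolated)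
Conditions: NaN(SiMe3)2, THF, −78 °C; then 5, −78 → −45 °C
Reagents that add atoms: none
Why: Evans asymmetric alkylation, in which the chelated Z-enolate is allylated on the face away from the benzyl group, sets the future C1 centre as R.

Step 3
Reactants: 7 (S)-4-benzyl-3-[(R)-2-ethylpent-4-enoyl]oxazolidin-2-one
Product: 8 (R)-2-ethylpent-4-en-1-ol
Conditions: LiBH4, MeOH (1 equiv), Et2O, 0 °C
Reagents that add atoms: none
Why: Reductive cleavage of the imide by borohydride attacks only the exocyclic carbonyl, so the alcohol is released without epimerisation and the auxiliary is recovered.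

Step 4
Reactants: 8 (R)-2-ethylpent-4-en-1-ol
Product: 9 (R)-2-ethylpent-4-enal
Conditions: TEMPO (10 mol %), PhI(OAc)2, CH2Cl2, rt; solution used directly
Reagents that add atoms: none
Why: TEMPO-catalysed oxidation of a primary alcohol stops at the aldehyde under near-neutral conditions and leaves the α-stereocentre intact.

Step 5
Reactants: 10 D-valinol, (R)-2-amino-3-methylbutan-1-ol
Product: 11 (R)-4-isopropyloxazolidin-2-one
Conditions: (EtO)2CO, K2CO3 (5 mol %), 130 °C, ethanol distilled off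
Reagents that add atoms: diethyl carbonate, CCOC(=O)OCC
Why: Cyclic carbamate formation by double acyl substitution on diethyl carbonate does not touch the stereocentre.

Step 6
Reactants: 12 triethyl 2-phosphonobutanoate; 13 propanal
Product: 15 ethyl (E)-2-ethylpent-2-enoate, via sodium phosphonate carbanion 14 (not isolated)
Conditions: NaH, THF, 0 °C; then 13, 0 °C → rt
Reagents that add atoms: none
Why: Horner–Wadsworth–Emmons olefination gives mainly the E-enoate, and this alkene geometry is in any case erased when the dienolate is formed in step 9.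

Step 7
Reactants: 15 ethyl (E)-2-ethylpent-2-enoate
Product: 16 (E)-2-ethylpent-2-enoic acid
Conditions: LiOH, THF/MeOH/H2O, 40 °C; then 1 M HCl
Reagents that add atoms: lithium hydroxide, [Li+].[OH-]
Why: Saponification of an unhindered ethyl ester proceeds cleanly without moving the double bond.

Step 8
Reactants: 16 (E)-2-ethylpent-2-enoic acid; 11 (R)-4-isopropyloxazolidin-2-one
Product: 18 (R)-3-[(E)-2-ethylpent-2-enoyl]-4-isopropyloxazolidin-2-one, via mixed pivalic anhydride 17 (not isolated)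
Conditions: t-BuCOCl, Et3N, THF, −20 °C; then 11, LiCl, −20 °C → rt
Reagents that add atoms: none
Why: N-acylation through a mixed anhydride works because the oxazolidinone attacks the less hindered enoyl carbonyl and not the pivaloyl one.

Step 9
Reactants: 18 (R)-3-[(E)-2-ethylpent-2-enoyl]-4-isopropyloxazolidin-2-one
Product: 20 (R)-3-[(1E,3E)-1-[(tert-butyldimethylsilyl)oxy]-2-ethylpenta-1,3-dien-1-yl]-4-isopropyloxazolidin-2-one, via sodium dienolate 19 (not isolated)
Conditions: NaN(SiMe3)2, THF, −78 °C; then TBSCl, −78 °C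
Reagents that add atoms: tert-butyldimethylsilyl chloride, CC(C)(C)[Si](C)(C)Cl
Why: Vinylogous (γ) enolisation followed by O-silylation gives the E,E-vinylketene silyl N,O-acetal, whose oxazolidinone ring is twisted out of the diene plane so that the isopropyl group shields one face.

Step 10
Reactants: 9 (R)-2-ethylpent-4-enal; 20 (R)-3-[(1E,3E)-1-[(tert-butyldimethylsilyl)oxy]-2-ethylpenta-1,3-dien-1-yl]-4-isopropyloxazolidin-2-one
Product: 21 (R)-3-[(2E,4R,5S,6R)-2,6-diethyl-5-hydroxy-4-methylnona-2,8-dienoyl]-4-isopropyloxazolidin-2-one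
Conditions: TiCl4 (1.0 equiv), CH2Cl2, −78 → −40 °C, 24 h; aq. NaHCO3
Reagents that add atoms: none
Why: Kobayashi-type vinylogous Mukaiyama aldol in which the TiCl4-activated aldehyde is attacked by the γ-carbon of 20 on the face opposite the isopropyl group through an open transition state, giving the E-enoyl imide and the 4,5-anti pair (4R,5S) under reagent control, the existing centre of 9 (ethyl versus allyl) exerting no real bias.

Step 11
Reactants: 21 (R)-3-[(2E,4R,5S,6R)-2,6-diethyl-5-hydroxy-4-methylnona-2,8-dienoyl]-4-isopropyloxazolidin-2-one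
Product: 22 (R)-3-[(2E,4R,5S,6R)-5-[(tert-butyldimethylsilyl)oxy]-2,6-diethyl-4-methylnona-2,8-dienoyl]-4-isopropyloxazolidin-2-one
Conditions: TBSOTf, 2,6-lutidine, CH2Cl2, −78 → 0 °C
Reagents that add atoms: tert-butyldimethylsilyl trifluoromethanesulfonate, CC(C)(C)[Si](C)(C)OS(=O)(=O)C(F)(F)F
Why: Silylation of the hindered secondary alcohol with the silyl triflate masks the future C2 ketone so that no 1,4-diketone or lactol chemistry can interfere later.

Step 12
Reactants: 22 (R)-3-[(2E,4R,5S,6R)-5-[(tert-butyldimethylsilyl)oxy]-2,6-diethyl-4-methylnona-2,8-dienoyl]-4-isopropyloxazolidin-2-one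
Product: 23 2-(trimethylsilyl)ethyl (2E,4R,5S,6R)-5-[(tert-butyldimethylsilyl)oxy]-2,6-diethyl-4-methylnona-2,8-dienoate
Conditions: Me3SiCH2CH2OH, n-BuLi, THF, 0 °C
Reagents that add atoms: 2-(trimethylsilyl)ethanol, C[Si](C)(C)CCO
Why: Alkoxide transesterification of the N-acyl oxazolidinone at the exocyclic carbonyl swaps the auxiliary for an ester that can later be removed by fluoride without attack at a hindered carbonyl.

Step 13
Reactants: 23 2-(trimethylsilyl)ethyl (2E,4R,5S,6R)-5-[(tert-butyldimethylsilyl)oxy]-2,6-diethyl-4-methylnona-2,8-dienoate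
Product: 25 2-(trimethylsilyl)ethyl (2E,4R,5S,6R)-5-[(tert-butyldimethylsilyl)oxy]-2,6-diethyl-4-methyl-8-oxooct-2-enoate, via vicinal diol 24 (not isolated)
Conditions: OsO4 (2 mol %), NaIO4 (4 equiv), 2,6-lutidine, dioxane/H2O 3:1, rt
Reagents that add atoms: osmium tetroxide, O=[Os](=O)(=O)=O; sodium periodate, [Na+].[O-]I(=O)(=O)=O (terminal source of the new carbonyl oxygen)
Why: Lemieux–Johnson oxidative cleavage, in which OsO4 dihydroxylates only the electron-rich monosubstituted alkene and periodate cleaves the diol, leaves the hindered electron-poor enoate and all stereocentres untouched.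

Step 14
Reactants: 26 (E)-(2-bromoethenyl)benzene; 27 ethynyltrimethylsilane
Product: 28 (E)-trimethyl(4-phenylbut-3-en-1-yn-1-yl)silane
Conditions: Pd(PPh3)2Cl2 (2 mol %), CuI (4 mol %), Et3N, THF, rt
Reagents that add atoms: none
Why: Sonogashira coupling of the vinyl bromide proceeds with retention of the E geometry.

Step 15
Reactants: 28 (E)-trimethyl(4-phenylbut-3-en-1-yn-1-yl)silane
Product: 29 (E)-but-1-en-3-yn-1-ylbenzene
Conditions: K2CO3 (0.2 equiv), MeOH, rt
Reagents that add atoms: none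
Why: Methanolysis of the alkynyl C–Si bond frees the terminal alkyne needed for carbometalation.

Step 16
Reactants: 29 (E)-but-1-en-3-yn-1-ylbenzene; 30 ethylmagnesium bromide
Product: 32 [(1E,3E)-3-ethyl-4-iodobuta-1,3-dien-1-yl]benzene, via dienylcopper 31 (not isolated)
Conditions: CuBr·SMe2, 30, Et2O/Me2S, −45 °C; then 29, −25 °C; then I2, THF, −60 → 0 °C
Reagents that add atoms: iodine, [I][I]
Why: Normant syn-carbocupration places ethyl on the internal alkyne carbon and copper on the terminal one on the same side, and iodinolysis with retention gives the iodide with ethyl cis to iodine, which is the dienone geometry needed later.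

Step 17
Reactants: 25 2-(trimethylsilyl)ethyl (2E,4R,5S,6R)-5-[(tert-butyldimethylsilyl)oxy]-2,6-diethyl-4-methyl-8-oxooct-2-enoate; 32 [(1E,3E)-3-ethyl-4-iodobuta-1,3-dien-1-yl]benzene
Product: 34 2-(trimethylsilyl)ethyl (2E,4R,5S,6R,9E,11E)-5-[(tert-butyldimethylsilyl)oxy]-2,6,10-triethyl-8-hydroxy-4-methyl-12-phenyldodeca-2,9,11-trienoate (both C8 epimers), via dienylchromium dichloride 33 (not isolated)
Conditions: CrCl2 (4 equiv), NiCl2 (1 mol %), DMSO, rt
Reagents that add atoms: none
Why: Nozaki–Hiyama–Kishi coupling forms the alkenylchromium species with retention of geometry and adds it only to the aldehyde, tolerating the ester, enoate and silyl ethers, while the unselectively formed carbinol centre is removed in step 18.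

Step 18
Reactants: 34 2-(trimethylsilyl)ethyl (2E,4R,5S,6R,9E,11E)-5-[(tert-butyldimethylsilyl)oxy]-2,6,10-triethyl-8-hydroxy-4-methyl-12-phenyldodeca-2,9,11-trienoate
Product: 35 2-(trimethylsilyl)ethyl (2E,4R,5S,6R,9E,11E)-5-[(tert-butyldimethylsilyl)oxy]-2,6,10-triethyl-4-methyl-8-oxo-12-phenyldodeca-2,9,11-trienoate
Conditions: Dess–Martin periodinane, CH2Cl2, 0 °C → rt
Reagents that add atoms: none
Why: Dess–Martin oxidation of the dienylic alcohol gives the cross-conjugated dienone, whose only enolisable site is the CH2 that will start the cascade.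

Step 19
Reactants: 35 2-(trimethylsilyl)ethyl (2E,4R,5S,6R,9E,11E)-5-[(tert-butyldimethylsilyl)oxy]-2,6,10-triethyl-4-methyl-8-oxo-12-phenyldodeca-2,9,11-trienoate
Product: 39 2-(trimethylsilyl)ethyl (1R,2R,3R,3aR,4S,5R,7aS)-2-[(tert-butyldimethylsilyl)oxy]-1,4,5-triethyl-3-methyl-5-[(E)-2-phenylethenyl]-7-{[(trifluoromethyl)sulfonyl]oxy}-2,3,3a,4,5,7a-hexahydro-1H-indene-4-carboxylate, via lithium dienolate 36 (not isolated), via cyclopentane ester enolate 37 (not isolated), via bicyclic lithium enolate 38 (not isolated)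
Conditions: LiN(SiMe3)2 (1.1 equiv), THF, −78 °C, then −78 → 0 °C, 2 h; then N-(5-chloropyridin-2-yl)triflimide, −78 → 0 °C
Reagents that add atoms: N-(5-chloropyridin-2-yl)-N-[(trifluoromethyl)sulfonyl]trifluoromethanesulfonamide (Comins reagent), FC(F)(F)S(=O)(=O)N(c1ccc(Cl)cn1)S(=O)(=O)C(F)(F)F
Why: Intramolecular double Michael addition, in which the Z-dienolate adds 5-exo to the enoate anti to both the ethyl-bearing and the methyl-bearing tether carbons (A1,3 strain minimised, hence trans ring fusion) and the resulting ester enolate then adds 6-endo to the E-dienone on the face fixed by the new ring, setting C4 and C5 with the two ethyl groups cis, after which the regiodefined enolate is O-triflated.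

Step 20
Reactants: 39 the enol triflate of step 19; 40 diethylzinc
Product: 41 2-(trimethylsilyl)ethyl (1R,2R,3R,3aS,4S,5R,7aS)-2-[(tert-butyldimethylsilyl)oxy]-1,4,5,7-tetraethyl-3-methyl-5-[(E)-2-phenylethenyl]-2,3,3a,4,5,7a-hexahydro-1H-indene-4-carboxylate
Conditions: Pd(dppf)Cl2 (5 mol %), 40 (1.5 equiv), THF, 50 °C
Reagents that add atoms: none
Why: Negishi coupling of the alkenyl triflate with the ethylzinc reagent keeps the double bond in place, the wide-bite-angle dppf ligand favouring reductive elimination over β-hydride elimination.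

Step 21
Reactants: 41 the bicyclic bis-silyl compound of step 20
Product: 42 (1R,2R,3R,3aS,4S,5R,7aS)-1,4,5,7-tetraethyl-2-hydroxy-3-methyl-5-[(E)-2-phenylethenyl]-2,3,3a,4,5,7a-hexahydro-1H-indene-4-carboxylic acid
Conditions: Bu4NF (6 equiv), THF, 50 °C; then 1 M HCl to pH 3
Reagents that add atoms: none
Why: Fluoride-induced β-elimination of the 2-(trimethylsilyl)ethyl ester and Si–O cleavage of the silyl ether unmask the acid and the alcohol without any attack at the hindered quaternary carbonyl.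

Step 22
Reactants: 42 the hydroxy acid of step 21
Product: 43 isospiculoic acid A, (1R,3R,3aS,4S,5R,7aS)-1,4,5,7-tetraethyl-3-methyl-2-oxo-5-[(E)-2-phenylethenyl]-2,3,3a,4,5,7a-hexahydro-1H-indene-4-carboxylic acid
Conditions: Dess–Martin periodinane, CH2Cl2, rt
Reagents that add atoms: none
Why: Dess–Martin oxidation of the secondary alcohol gives the ketone under non-basic conditions, and C1 and C3 already hold the thermodynamically preferred configuration (each substituent trans to the adjacent ring-fusion bond), so they are not at risk.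

## Compound list

1 | (S)-4-benzyloxazolidin-2-one | O=C1N[C@@H](Cc2ccccc2)CO1 | starting material
2 | butanoyl chloride | CCCC(=O)Cl | starting material
3 | N-lithio (S)-4-benzyloxazolidin-2-one (not isolated) | [Li]N1[C@@H](Cc2ccccc2)COC1=O | intermediate
4 | (S)-4-benzyl-3-butanoyloxazolidin-2-one | CCCC(=O)N1[C@@H](Cc2ccccc2)COC1=O | intermediate
5 | allyl iodide (3-iodoprop-1-ene) | C=CCI | starting material
6 | sodium (Z)-enolate of 4 (not isolated) | CC/C=C(\O[Na])N1[C@@H](Cc2ccccc2)COC1=O | intermediate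
7 | (S)-4-benzyl-3-[(R)-2-ethylpent-4-enoyl]oxazolidin-2-one | CC[C@H](CC=C)C(=O)N1[C@@H](Cc2ccccc2)COC1=O | intermediate
8 | (R)-2-ethylpent-4-en-1-ol | CC[C@H](CC=C)CO | intermediate
9 | (R)-2-ethylpent-4-enal | CC[C@H](CC=C)C=O | intermediate
10 | D-valinol, (R)-2-amino-3-methylbutan-1-ol | CC(C)[C@@H](N)CO | starting material
11 | (R)-4-isopropyloxazolidin-2-one | CC(C)[C@@H]1COC(=O)N1 | intermediate
12 | triethyl 2-phosphonobutanoate | CCOC(=O)C(CC)P(=O)(OCC)OCC | starting material
13 | propanal | CCC=O | starting material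
14 | sodium carbanion of 12 (not isolated) | CCOC(=O)[C-](CC)P(=O)(OCC)OCC.[Na+] | intermediate
15 | ethyl (E)-2-ethylpent-2-enoate | CC/C=C(\CC)C(=O)OCC | intermediate
16 | (E)-2-ethylpent-2-enoic acid | CC/C=C(\CC)C(=O)O | intermediate
17 | (E)-2-ethylpent-2-enoic pivalic anhydride (not isolated) | CC/C=C(\CC)C(=O)OC(=O)C(C)(C)C | intermediate
18 | (R)-3-[(E)-2-ethylpent-2-enoyl]-4-isopropyloxazolidin-2-one | CC/C=C(\CC)C(=O)N1[C@H](C(C)C)COC1=O | intermediate
19 | sodium (1E,3E)-dienolate of 18 (not isolated) | C/C=C/C(CC)=C(/O[Na])N1[C@H](C(C)C)COC1=O | intermediate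
20 | (R)-3-[(1E,3E)-1-[(tert-butyldimethylsilyl)oxy]-2-ethylpenta-1,3-dien-1-yl]-4-isopropyloxazolidin-2-one | C/C=C/C(CC)=C(/O[Si](C)(C)C(C)(C)C)N1[C@H](C(C)C)COC1=O | intermediate
21 | (R)-3-[(2E,4R,5S,6R)-2,6-diethyl-5-hydroxy-4-methylnona-2,8-dienoyl]-4-isopropyloxazolidin-2-one | O=C1OC[C@@H](C(C)C)N1C(=O)/C(CC)=C/[C@@H](C)[C@@H](O)[C@H](CC)CC=C | intermediate
22 | (R)-3-[(2E,4R,5S,6R)-5-[(tert-butyldimethylsilyl)oxy]-2,6-diethyl-4-methylnona-2,8-dienoyl]-4-isopropyloxazolidin-2-one | O=C1OC[C@@H](C(C)C)N1C(=O)/C(CC)=C/[C@@H](C)[C@@H](O[Si](C)(C)C(C)(C)C)[C@H](CC)CC=C | intermediate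
23 | 2-(trimethylsilyl)ethyl (2E,4R,5S,6R)-5-[(tert-butyldimethylsilyl)oxy]-2,6-diethyl-4-methylnona-2,8-dienoate | C[Si](C)(C)CCOC(=O)/C(CC)=C/[C@@H](C)[C@@H](O[Si](C)(C)C(C)(C)C)[C@H](CC)CC=C | intermediate
24 | 2-(trimethylsilyl)ethyl (2E,4R,5S,6R)-5-[(tert-butyldimethylsilyl)oxy]-2,6-diethyl-8,9-dihydroxy-4-methylnon-2-enoate (both C8 epimers; not isolated) | C[Si](C)(C)CCOC(=O)/C(CC)=C/[C@@H](C)[C@@H](O[Si](C)(C)C(C)(C)C)[C@H](CC)CC(O)CO | intermediate
25 | 2-(trimethylsilyl)ethyl (2E,4R,5S,6R)-5-[(tert-butyldimethylsilyl)oxy]-2,6-diethyl-4-methyl-8-oxooct-2-enoate | C[Si](C)(C)CCOC(=O)/C(CC)=C/[C@@H](C)[C@@H](O[Si](C)(C)C(C)(C)C)[C@H](CC)CC=O | intermediate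
26 | (E)-(2-bromoethenyl)benzene | Br/C=C/c1ccccc1 | starting material
27 | ethynyltrimethylsilane | C#C[Si](C)(C)C | starting material
28 | (E)-trimethyl(4-phenylbut-3-en-1-yn-1-yl)silane | C[Si](C)(C)C#C/C=C/c1ccccc1 | intermediate
29 | (E)-but-1-en-3-yn-1-ylbenzene | C#C/C=C/c1ccccc1 | intermediate
30 | ethylmagnesium bromide | CC[Mg]Br | starting material
31 | [(1E,3E)-2-ethyl-4-phenylbuta-1,3-dien-1-yl]copper (not isolated) | [Cu]/C=C(CC)/C=C/c1ccccc1 | intermediate
32 | [(1E,3E)-3-ethyl-4-iodobuta-1,3-dien-1-yl]benzene | I/C=C(CC)/C=C/c1ccccc1 | intermediate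
33 | [(1E,3E)-2-ethyl-4-phenylbuta-1,3-dien-1-yl]chromium dichloride (not isolated) | Cl[Cr](Cl)/C=C(CC)/C=C/c1ccccc1 | intermediate
34 | 2-(trimethylsilyl)ethyl (2E,4R,5S,6R,9E,11E)-5-[(tert-butyldimethylsilyl)oxy]-2,6,10-triethyl-8-hydroxy-4-methyl-12-phenyldodeca-2,9,11-trienoate (both C8 epimers) | C[Si](C)(C)CCOC(=O)/C(CC)=C/[C@@H](C)[C@@H](O[Si](C)(C)C(C)(C)C)[C@H](CC)CC(O)/C=C(CC)/C=C/c1ccccc1 | intermediate
35 | 2-(trimethylsilyl)ethyl (2E,4R,5S,6R,9E,11E)-5-[(tert-butyldimethylsilyl)oxy]-2,6,10-triethyl-4-methyl-8-oxo-12-phenyldodeca-2,9,11-trienoate | C[Si](C)(C)CCOC(=O)/C(CC)=C/[C@@H](C)[C@@H](O[Si](C)(C)C(C)(C)C)[C@H](CC)CC(=O)/C=C(CC)/C=C/c1ccccc1 | intermediate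
36 | lithium (7Z)-dienolate of 35 (not isolated) | C[Si](C)(C)CCOC(=O)/C(CC)=C/[C@@H](C)[C@@H](O[Si](C)(C)C(C)(C)C)[C@H](CC)/C=C(\O[Li])/C=C(CC)/C=C/c1ccccc1 | intermediate
37 | lithium ester enolate of the all-trans cyclopentane mono-adduct (enolate geometry not assigned; not isolated) | O=C(/C=C(CC)/C=C/c1ccccc1)[C@@H]1[C@@H](CC)[C@H](O[Si](C)(C)C(C)(C)C)[C@H](C)[C@H]1C(CC)=C(O[Li])OCC[Si](C)(C)C | intermediate
38 | bicyclic lithium enolate, C7–OLi analogue of 39 (not isolated) | [Li]OC1=C[C@](/C=C/c2ccccc2)(CC)[C@@](CC)(C(=O)OCC[Si](C)(C)C)[C@H]2[C@H]1[C@@H](CC)[C@H](O[Si](C)(C)C(C)(C)C)[C@@H]2C | intermediate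
39 | 2-(trimethylsilyl)ethyl (1R,2R,3R,3aR,4S,5R,7aS)-2-[(tert-butyldimethylsilyl)oxy]-1,4,5-triethyl-3-methyl-5-[(E)-2-phenylethenyl]-7-{[(trifluoromethyl)sulfonyl]oxy}-2,3,3a,4,5,7a-hexahydro-1H-indene-4-carboxylate | FC(F)(F)S(=O)(=O)OC1=C[C@](/C=C/c2ccccc2)(CC)[C@@](CC)(C(=O)OCC[Si](C)(C)C)[C@H]2[C@H]1[C@@H](CC)[C@H](O[Si](C)(C)C(C)(C)C)[C@@H]2C | intermediate
40 | diethylzinc | CC[Zn]CC | starting material
41 | 2-(trimethylsilyl)ethyl (1R,2R,3R,3aS,4S,5R,7aS)-2-[(tert-butyldimethylsilyl)oxy]-1,4,5,7-tetraethyl-3-methyl-5-[(E)-2-phenylethenyl]-2,3,3a,4,5,7a-hexahydro-1H-indene-4-carboxylate | CCC1=C[C@](/C=C/c2ccccc2)(CC)[C@@](CC)(C(=O)OCC[Si](C)(C)C)[C@H]2[C@H]1[C@@H](CC)[C@H](O[Si](C)(C)C(C)(C)C)[C@@H]2C | intermediate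
42 | (1R,2R,3R,3aS,4S,5R,7aS)-1,4,5,7-tetraethyl-2-hydroxy-3-methyl-5-[(E)-2-phenylethenyl]-2,3,3a,4,5,7a-hexahydro-1H-indene-4-carboxylic acid | CCC1=C[C@](/C=C/c2ccccc2)(CC)[C@@](CC)(C(=O)O)[C@H]2[C@H]1[C@@H](CC)[C@H](O)[C@@H]2C | intermediate
43 | isospiculoic acid A, (1R,3R,3aS,4S,5R,7aS)-1,4,5,7-tetraethyl-3-methyl-2-oxo-5-[(E)-2-phenylethenyl]-2,3,3a,4,5,7a-hexahydro-1H-indene-4-carboxylic acid | CCC1=C[C@](/C=C/c2ccccc2)(CC)[C@@](CC)(C(=O)O)[C@H]2[C@H]1[C@@H](CC)C(=O)[C@@H]2C | target

## Step count and risks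

Total: 22 steps. Longest linear sequence: 14 steps (steps 1–4, 10–13 and 17–22; the chain 6–9, 10–13, 17–22 is equally long), which is 64 % of the total. The other branches are step 5 and steps 14–16.

The three steps most likely to fail:

**Step 19 (double Michael cascade).** The ester enolate 37 may be quenched by proton transfer before it closes the hindered C4–C5 bond, or the C4 centre may scramble by rotation. The fallback sets out from dienone 35 and comes back at triflate 39. Treat 35 with Et3SiOTf and Et3N (CH2Cl2, −78 °C) to obtain the triethylsilyl dienol ether F1, a 2-silyloxy triene. Heat it in toluene at 110 °C so that both rings close in a concerted intramolecular Diels–Alder reaction, giving the bicyclic silyl enol ether F2. Cleave its Si–O bond with MeLi (THF, 0 °C) to regenerate lithium enolate 38 and triflate it as in step 19 to reach 39.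

**Step 16 (ethylcupration of the conjugated enyne).** Regio- or stereoisomeric dienylcopper species would give the wrong iodide. The fallback sets out from aldehyde 25 and comes back at dienone 35, so that iodide 32 and steps 17 and 18 are not needed. Add lithium but-1-yn-1-ide (but-1-yne, n-BuLi, THF, −78 °C) to 25 to give the propargylic alcohol F3, and oxidise it with Dess–Martin periodinane to the ynone F4. Then add (E)-2-phenylethenylboronic acid across the triple bond with [Rh(OH)(cod)]2 in dioxane/H2O; this syn hydro-alkenylation places the styryl group trans to the carbonyl and delivers 35.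

**Step 20 (ethyl transfer to a hindered enol triflate).** β-Hydride elimination could give the reduced alkene. The fallback sets out from triflate 39 and comes back at 41. A Stille coupling of 39 with tributyl(vinyl)stannane (Pd(PPh3)4, LiCl, THF, 60 °C) gives the 7-vinyl diene F5. Its terminal vinyl group alone is then reduced with diimide (2-nitrobenzenesulfonylhydrazide, Et3N, CH2Cl2, rt), which spares the trisubstituted ring alkene and the styryl group, to give 41.

## Further compounds

F1 | step 19 | 2-(trimethylsilyl)ethyl (2E,4R,5R,6R,7Z,9E,11E)-5-[(tert-butyldimethylsilyl)oxy]-2,6,10-triethyl-4-methyl-12-phenyl-8-[(triethylsilyl)oxy]dodeca-2,7,9,11-tetraenoate | C[Si](C)(C)CCOC(=O)/C(CC)=C/[C@@H](C)[C@@H](O[Si](C)(C)C(C)(C)C)[C@H](CC)/C=C(\O[Si](CC)(CC)CC)/C=C(CC)/C=C/c1ccccc1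
F2 | step 19 | 2-(trimethylsilyl)ethyl (1R,2R,3R,3aR,4S,5R,7aS)-2-[(tert-butyldimethylsilyl)oxy]-1,4,5-triethyl-3-methyl-5-[(E)-2-phenylethenyl]-7-[(triethylsilyl)oxy]-2,3,3a,4,5,7a-hexahydro-1H-indene-4-carboxylate | CC[Si](CC)(CC)OC1=C[C@](/C=C/c2ccccc2)(CC)[C@@](CC)(C(=O)OCC[Si](C)(C)C)[C@H]2[C@H]1[C@@H](CC)[C@H](O[Si](C)(C)C(C)(C)C)[C@@H]2C
F3 | step 16 | 2-(trimethylsilyl)ethyl (2E,4R,5S,6R)-5-[(tert-butyldimethylsilyl)oxy]-2,6-diethyl-8-hydroxy-4-methyldodec-2-en-9-ynoate (both C8 epimers) | C[Si](C)(C)CCOC(=O)/C(CC)=C/[C@@H](C)[C@@H](O[Si](C)(C)C(C)(C)C)[C@H](CC)CC(O)C#CCC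
F4 | step 16 | 2-(trimethylsilyl)ethyl (2E,4R,5S,6R)-5-[(tert-butyldimethylsilyl)oxy]-2,6-diethyl-4-methyl-8-oxododec-2-en-9-ynoate | C[Si](C)(C)CCOC(=O)/C(CC)=C/[C@@H](C)[C@@H](O[Si](C)(C)C(C)(C)C)[C@H](CC)CC(=O)C#CCC
F5 | step 20 | 2-(trimethylsilyl)ethyl (1R,2R,3R,3aS,4S,5R,7aS)-2-[(tert-butyldimethylsilyl)oxy]-7-ethenyl-1,4,5-triethyl-3-methyl-5-[(E)-2-phenylethenyl]-2,3,3a,4,5,7a-hexahydro-1H-indene-4-carboxylate | C=CC1=C[C@](/C=C/c2ccccc2)(CC)[C@@](CC)(C(=O)OCC[Si](C)(C)C)[C@H]2[C@H]1[C@@H](CC)[C@H](O[Si](C)(C)C(C)(C)C)[C@@H]2C
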